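If the target in the alpha run keeps one share of whatever has dissolved, then part of what I take out comes back from the rest, so I reckon with fractions left.

| setting | alpha | zeta | flask |
|---|---|---|---|
| solid substrate | 0.026 M | 0.013 M | 0.026 M |
| temperature | 25 °C | 31 °C | 25 °C |
| remark | the very flask that is asked about, followed so far | run made earlier |  |
| time |  |  | 1.5 h |

| run | time / min | target / % | solid substrate / % |
|---|---|---|---|
| alpha | 6.00 | 5.3 | 76.5 |
| alpha | 20.0 | 12.9 | 39.6 |
| alpha | 30.0 | 17.5 | 16.6 |
| alpha | 50.0 | 20.3 | 0 |
| alpha | 80.0 | 15.6 | 0 |
| zeta | 4.00 | 6.0 | 67.8 |
| zeta | 8.00 | 14.4 | 41.8 |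
| zeta | 15.0 | 25.7 | 0 |
| zeta | 25.0 | 20.2 | 0 |
| zeta | 50.0 | 14.0 | 0.2 |

(scatter of a reading: 1 percentage point)

- given per volume of solution although it is solid: solid substrate
- target taken out counts as made
- at the start none of the solid substrate is in solution

- larch: change nothing and wait 25 min more
- cedar: at 1.5 h raise the temperature by 25 K, then wait 25 min
- birch: at 1.5 h take out 90% of the target then present, then wait 25 min

1. target, in percent of the solid substrate first charged, at 1.5 h
2. the remedy with the largest gain of target, or "none" below 2 percentage points (larch / cedar / birch / none)
3. target present, with what was taken out counted in, in percent of the solid substrate first charged, after cedar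
4. target present, with what was taken out counted in, in percent of the solid substrate first charged, after birch

Let s be the share of the dissolved substrate that stands as target. Pooling the alpha readings up to 30.0 min gives s = 21.3%, and singly it reads 22.6% at 6.00 min and 21.0% at 30.0 min. It stands at the first reading, earlier than the end of the wait, so I read it as a fast balance (a pre-equilibrium) with forms I cannot see, and I let it return within the wait. Taking out 90% of the target then removes a fraction s times that of the pool in this balance, leaving 80.8% of it.

But s holds no time, so one number is not enough. With the solid reading 0%, the alpha target falls between its last two readings at k = 0.00878 min⁻¹, and I let the whole pool fall at that rate, which leaves a fraction f = 80.3% over the wait. For the flask I reckon 14.3% now, 11.5% after larch, and 22.1% after birch, a gain of 7.8 percentage points, above the margin.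

The forecast gives 14.4% now, 1% after cedar, 14.2% after birch, and as best none: “It peaks near 21 %, then falls once the solid is gone, so nothing is left to feed it.”

The flask gives 14.7%, with 1.18% after cedar and 23.4% after birch; the best is birch, gaining 8.7 points.

    solid substrate ⇌ starting material, rate k1*(cs1 - [starting material]) while solid is left; crystals form when [starting material] > cs1 (solubility = 19.0 mM, k = 0.0570 min⁻¹)
    starting material ⇌ target (K = 0.470, k = 0.410 min⁻¹, Ea = 78.0 kJ mol⁻¹, ΔH = 46.0 kJ mol⁻¹)
    isomer of the product ⇌ starting material (k = 0.0580 min⁻¹, Ea = 98.0 kJ mol⁻¹)
    target → over-reaction product (k = 0.0260 min⁻¹, Ea = 84.0 kJ mol⁻¹)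
    target ⇌ isomer of the product (K = 1.20, k = 0.140 min⁻¹, Ea = 90.0 kJ mol⁻¹, ΔH = 7.00 kJ mol⁻¹)
    (constants at 25 °C)

At 90.0 min this flask holds starting material 31.8% and isomer of the product 18.4% beside target 14.7%, so target is 22.7% of these three. The neighbouring flask, read at 40.0 min, holds over-reaction product 12.8%, so s applied to the remainder gives 18.6%, and that flask holds target 20.1%.

The readings were computed for substances that don't exist.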